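**Retrosynthetic overview**

1. Locants: ring E (piperidine) N1, C2 (CH3), C3–C6; ring C (cyclopentane) C7 (bears C6), C8, C9, C10, C11 (O, CH3); ring D (lactone) C10, C11, O, C12 (C=O), C13; ring B C9, C10, C13=C14, C15 (OH), C16; ring A C15, C16 and four CH2.
2. Last disconnections: C15–OH by γ-oxygenation of a C14=C15 β,γ-unsaturated lactone; rings B and D together (bonds C10–C13 and C9–C16) by an ester-tethered intramolecular Diels–Alder reaction of a (cyclohexenyl)acrylate (ring A bought) onto the C9=C10 cyclopentene of a C11 tertiary allylic alcohol.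
3. That alcohol comes from a C7-substituted cyclopentenone (MeLi at C11; enone by Ito–Saegusa oxidation), and the ketone from syn-hydrogenation and N-acetylation of the bicyclic vinylogous amide N1–C6=C7–C11=O, which sets C6 and C7 from C2.
4. Key disconnection: ring E is closed onto bought ring C by making C4–C5 and N1–C2 in one flask from 2-acetylcyclopentanone, the cyclic sulfate of (R)-butane-1,3-diol and ammonia. The enabling feature is that N1 on C6 and the lactone oxygen on C11 are 1,3-related through C7, so C6/C7/C11 are a masked 1,3-diketone whose acetyl CH3 is C5, while C2(CH3)–C3–C4 is a butane-1,3-diol unit with C2 at the alcohol level.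
5. Ring order: C (bought) → E (step 2) → A (bought) → B and D (step 8); stereochemical relay C2 (chiral pool) → C6, C7 → C11 → C9, C10, C16 → C15.

Key step: step 2

Remark: (R)-butane-1,3-diol, 2-acetylcyclopentanone and cyclohex-1-ene-1-carbaldehyde are taken as commercial; ammonia is assumed to condense (reversibly) with the side-chain carbonyl of a 2-acylcyclopentanone, where the C=C of the enaminone is exocyclic to the five-membered ring.

**Route**

Step 1
Reactants: 1 (3R)-butane-1,3-diol
Product: 3 (4R)-4-methyl-1,3,2-dioxathiane 2,2-dioxide, via cyclic sulfite 2 (not isolated)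
Conditions: SOCl2, CH2Cl2, 0 °C → rt; then RuCl3 (cat.), NaIO4, MeCN–H2O, 0 °C
Reagents that add atoms: thionyl chloride ClS(Cl)=O; sodium periodate [Na+].[O-]I(=O)(=O)=O
Why: Standard two-stage cyclic sulfate synthesis (diol to cyclic sulfite, then ruthenium-catalysed periodate oxidation), which does not touch the carbinol stereocentre.

Step 2
Reactants: 4 2-acetylcyclopentan-1-one; 3 (4R)-4-methyl-1,3,2-dioxathiane 2,2-dioxide
Product: 8 (2Z)-2-[(6S)-6-methylpiperidin-2-ylidene]cyclopentan-1-one, via dilithium dianion 5 (not isolated), via alkyl sulfate enolate 6 (not isolated), via acyclic enaminone sulfate 7 (not isolated)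
Conditions: LDA (2.1 equiv), THF, 0 °C; 3, −78 → 0 °C; then NH4OAc (10 equiv), MeOH, rt, then 65 °C
Reagents that add atoms: ammonium acetate [NH4+].CC(=O)[O-]
Why: Proposed new method: the 1,3-dianion 5 of diketone 4 should attack cyclic sulfate 3 with its terminal carbanion (the acetyl carbon, later C5) at the unhindered primary O–CH2 carbon (later C4) in an SN2 opening that forms C4–C5 and leaves the secondary carbon as the alkyl sulfate of enolate 6; ammonium acetate then turns the 1,3-diketone into the primary (Z)-enaminone 7, whose nitrogen displaces the secondary sulfate and forms N1–C2. The closest known reaction types are the γ-alkylation of 1,3-dicarbonyl dianions, the double displacement of cyclic sulfates by nitrogen nucleophiles (amidines to imidazolines, amines to aziridines) and the cyclisation of ω-halo 1,3-dicarbonyl compounds with amines to cyclic enaminones; their merger in one flask with a 1,3-cyclic sulfate and ammonia as three components is the untested part. Ring E closes in the 6-exo-tet mode. The only new stereocentre, C2, becomes S by SN2 inversion of the R carbinol carbon of diol 1, so it is set by the chiral pool and not by the substrate. The step needs attack at the primary and not the secondary carbon of 3 (sterics), C-alkylation at the terminal carbon and not at C7 or C10 (the last-formed, most basic carbanion of the dianion reacts first), and closure through nitrogen and not through oxygen or C7. The last point is secured by keeping the enolate stage cold so that the sulfate monoester survives, by forming the enaminone at room temperature before heating, and by ring size and sterics: nitrogen on C6 closes a six-membered ring, the carbonyl oxygen of 7 would need an eight-membered ring, C7 would have to become a quaternary spiro centre, and enaminone formation is reversible so that a regioisomeric enaminone can funnel back.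

Step 3
Reactants: 8 (2Z)-2-[(6S)-6-methylpiperidin-2-ylidene]cyclopentan-1-one
Product: 10 (2R)-2-[(2S,6S)-1-acetyl-6-methylpiperidin-2-yl]cyclopentan-1-one, via amino ketone acetate salt 9 (not isolated)
Conditions: H2 (5 atm), PtO2 (10 mol %), AcOH (1.1 equiv), EtOAc, rt, stopped after one equivalent of H2; filter; then AcCl, i-Pr2NEt, CH2Cl2, 0 °C
Reagents that add atoms: acetyl chloride CC(=O)Cl
Why: Heterogeneous catalytic hydrogenation of the hydrogen-bonded (Z)-β-enaminone should add both hydrogens to one face (syn addition) and to the face of ring E opposite the C2 methyl group, which sets C6 (S, cis to C2–CH3) and C7 (R) together; the acetic acid holds the amine as its salt against retro-Mannich epimerisation until N-acylation with acetyl chloride gives the amide.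

Step 4
Reactants: 10 (2R)-2-[(2S,6S)-1-acetyl-6-methylpiperidin-2-yl]cyclopentan-1-one
Product: 12 (5R)-5-[(2S,6S)-1-acetyl-6-methylpiperidin-2-yl]cyclopent-2-en-1-one, via silyl enol ether 11 (not isolated)
Conditions: LDA, TMSCl, THF, −78 °C; then Pd(OAc)2 (1.05 equiv), MeCN, rt
Reagents that add atoms: none
Why: Ito–Saegusa oxidation, in which kinetic deprotonation at the unhindered C10 methylene (internal TMSCl quench) gives the less substituted silyl enol ether and Pd(OAc)2 dehydrogenates it to the C9=C10 enone without touching the C7 stereocentre.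

Step 5
Reactants: 12 (5R)-5-[(2S,6S)-1-acetyl-6-methylpiperidin-2-yl]cyclopent-2-en-1-one
Product: 13 (1R,5R)-5-[(2S,6S)-1-acetyl-6-methylpiperidin-2-yl]-1-methylcyclopent-2-en-1-ol
Conditions: MeLi, CeCl3, THF, −78 °C
Reagents that add atoms: methyllithium [Li]C
Why: 1,2-Addition of the weakly basic organocerium reagent to the enone carbonyl from the face opposite the bulky C7 substituent should set C11 (CH3 trans and OH cis to the piperidine) while avoiding enolisation at C7 and attack on the amide.

Step 6
Reactants: 14 cyclohex-1-ene-1-carbaldehyde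
Product: 15 (2E)-3-(cyclohex-1-en-1-yl)prop-2-enoic acid
Conditions: malonic acid, pyridine, piperidine (cat.), 90 °C
Reagents that add atoms: malonic acid OC(=O)CC(=O)O
Why: Doebner–Knoevenagel condensation with decarboxylation, which gives the (E)-dienoic acid.

Step 7
Reactants: 15 (2E)-3-(cyclohex-1-en-1-yl)prop-2-enoic acid; 13 (1R,5R)-5-[(2S,6S)-1-acetyl-6-methylpiperidin-2-yl]-1-methylcyclopent-2-en-1-ol
Product: 18 (1R,5R)-5-[(2S,6S)-1-acetyl-6-methylpiperidin-2-yl]-1-methylcyclopent-2-en-1-yl (2E)-3-(cyclohex-1-en-1-yl)prop-2-enoate, via acid chloride 16 (not isolated), via lithium alkoxide 17 (not isolated)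
Conditions: 15, (COCl)2, DMF (cat.), CH2Cl2, 0 °C → rt, concentrate; 13, LiHMDS, THF, −78 °C, then 16, −78 → 0 °C
Reagents that add atoms: none
Why: O-Acylation of a hindered tertiary lithium alkoxide with an acid chloride, a base-mediated esterification that avoids the acid which would ionise the tertiary allylic alcohol.

Step 8
Reactants: 18 (1R,5R)-5-[(2S,6S)-1-acetyl-6-methylpiperidin-2-yl]-1-methylcyclopent-2-en-1-yl (2E)-3-(cyclohex-1-en-1-yl)prop-2-enoate
Product: 19 tetracyclic β,γ-unsaturated lactone (C14=C15 alkene; C13–H trans to C10–H and cis to C16–H)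
Conditions: BHT (cat.), toluene (0.01 M), 170 °C, sealed tube (base-washed glass)
Reagents that add atoms: none
Why: Thermal intramolecular Diels–Alder reaction of the electron-poor dienoate (C13=C14–C15=C16) with the tethered cyclopentene (C9=C10), in which the three-atom ester tether forces addition to the face of ring C that carries the ester oxygen (rings B, C and D all-cis at C9, C10 and C11 by suprafacial addition) and the exo transition state, with ring C and its C7 substituent turned away from the diene, sets C16–H trans to C9–H.

Step 9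
Reactants: 19 tetracyclic β,γ-unsaturated lactone
Product: 21 target CNP0529632.1, via hydroperoxide 20 (not isolated)
Conditions: DBU, O2 (1 atm), MeCN, rt; then PPh3
Reagents that add atoms: dioxygen O=O
Why: Base-mediated autoxidation of a β,γ-unsaturated lactone, in which the extended enolate formed at C13 should take up O2 at the γ-carbon C15 (restoring conjugation as C13=C14) along the axial direction anti to C16–H to give the trans-fused tertiary hydroperoxide, which PPh3 reduces to the alcohol.

**Compound list**

1 | (3R)-butane-1,3-diol | C[C@@H](O)CCO | starting material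
2 | (4R)-4-methyl-1,3,2-dioxathiane 2-oxide (cyclic sulfite, both sulfur epimers, not isolated) | C[C@@H]1CCOS(=O)O1 | intermediate
3 | (4R)-4-methyl-1,3,2-dioxathiane 2,2-dioxide | C[C@@H]1CCOS(=O)(=O)O1 | intermediate
4 | 2-acetylcyclopentan-1-one | CC(=O)C1CCCC1=O | starting material
5 | dilithium 1,3-dianion of 2-acetylcyclopentan-1-one (not isolated) | [Li+].[Li+].C=C([O-])C1=C([O-])CCC1 | intermediate
6 | dilithium salt of the enolate of (2R)-6-oxo-6-(2-oxocyclopentyl)hexan-2-yl sulfate (not isolated) | [Li+].[Li+].C[C@H](CCCC(=O)[C-]1CCCC1=O)OS(=O)(=O)[O-] | intermediate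
7 | lithium (2R,6Z)-6-amino-6-(2-oxocyclopentylidene)hexan-2-yl sulfate (not isolated) | [Li+].C[C@H](CCC/C(N)=C1\CCCC1=O)OS(=O)(=O)[O-] | intermediate
8 | (2Z)-2-[(6S)-6-methylpiperidin-2-ylidene]cyclopentan-1-one | C[C@H]1CCC/C(N1)=C1\CCCC1=O | intermediate
9 | acetate salt of (2R)-2-[(2S,6S)-6-methylpiperidin-2-yl]cyclopentan-1-one (not isolated) | CC(=O)O.N1[C@@H](C)CCC[C@H]1[C@H]1CCCC1=O | intermediate
10 | (2R)-2-[(2S,6S)-1-acetyl-6-methylpiperidin-2-yl]cyclopentan-1-one | CC(=O)N1[C@@H](C)CCC[C@H]1[C@H]1CCCC1=O | intermediate
11 | 1-[(2S,6S)-2-methyl-6-[(1R)-2-(trimethylsilyloxy)cyclopent-2-en-1-yl]piperidin-1-yl]ethan-1-one (not isolated) | CC(=O)N1[C@@H](C)CCC[C@H]1[C@H]1CCC=C1O[Si](C)(C)C | intermediate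
12 | (5R)-5-[(2S,6S)-1-acetyl-6-methylpiperidin-2-yl]cyclopent-2-en-1-one | CC(=O)N1[C@@H](C)CCC[C@H]1[C@H]1CC=CC1=O | intermediate
13 | (1R,5R)-5-[(2S,6S)-1-acetyl-6-methylpiperidin-2-yl]-1-methylcyclopent-2-en-1-ol | CC(=O)N1[C@@H](C)CCC[C@H]1[C@H]1CC=C[C@@]1(C)O | intermediate
14 | cyclohex-1-ene-1-carbaldehyde | O=CC1=CCCCC1 | starting material
15 | (2E)-3-(cyclohex-1-en-1-yl)prop-2-enoic acid | OC(=O)/C=C/C1=CCCCC1 | intermediate
16 | (2E)-3-(cyclohex-1-en-1-yl)prop-2-enoyl chloride (not isolated) | ClC(=O)/C=C/C1=CCCCC1 | intermediate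
17 | lithium alkoxide of 13 (not isolated) | [Li+].CC(=O)N1[C@@H](C)CCC[C@H]1[C@H]1CC=C[C@@]1(C)[O-] | intermediate
18 | (1R,5R)-5-[(2S,6S)-1-acetyl-6-methylpiperidin-2-yl]-1-methylcyclopent-2-en-1-yl (2E)-3-(cyclohex-1-en-1-yl)prop-2-enoate | CC(=O)N1[C@@H](C)CCC[C@H]1[C@H]1CC=C[C@@]1(C)OC(=O)/C=C/C1=CCCCC1 | intermediate
19 | Diels–Alder adduct: rings A–D closed, C14=C15 alkene, lactone trans-fused to ring B (C13–H trans to C10–H, cis to C16–H), N-acetyl-cis-2,6-piperidine on C7 | CC(=O)N1[C@@H](C)CCC[C@H]1[C@H]1C[C@@H]2[C@H]3[C@H](C=C4CCCC[C@@H]24)C(=O)O[C@@]13C | intermediate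
20 | C15 hydroperoxide of the target (C13=C14 alkylidene lactone, OOH trans to C16–H, not isolated) | CC(=O)N1[C@@H](C)CCC[C@H]1[C@H]1C[C@@H]2[C@H]3C(=C[C@]4(OO)CCCC[C@@H]24)C(=O)O[C@@]13C | intermediate
21 | CNP0529632.1: 1-acetyl-(2S,6S)-2-methylpiperidine carrying at C6 the tetracyclic C15-hydroxy C13=C14 alkylidene lactone (C7 R, C9 S, C10 S, C11 R, C15 S, C16 S) | CC(=O)N1[C@@H](C)CCC[C@H]1[C@H]1C[C@@H]2[C@H]3C(=C[C@]4(O)CCCC[C@@H]24)C(=O)O[C@@]13C | target

**Step count and risks**

Total step count: 9. Longest linear sequence: 8 steps (steps 1, 2, 3, 4, 5, 7, 8, 9 from (3R)-butane-1,3-diol); step 6 is a one-step side branch.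

Steps most likely to fail:

1. Step 2 (proposed new method). The process at risk is the second stage: the enol(ate) oxygen or C7 may close the ring instead of nitrogen, or displacement of the secondary sulfate monoester may be so slow that elimination and solvolysis take over. The fallback uses known chemistry and sets out from 4. Condensation of 4 with commercial (3S)-3-aminobutan-1-ol (toluene, cat. AcOH, water removal) should give the secondary enaminone (2Z)-2-[1-[[(2S)-4-hydroxybutan-2-yl]amino]ethylidene]cyclopentan-1-one F1, in which N1–C2 comes from the chiral pool with retention. An Appel reaction (iodine, PPh3, imidazole) converts it into the iodide (2Z)-2-[1-[[(2S)-4-iodobutan-2-yl]amino]ethylidene]cyclopentan-1-one F2. Treatment with LDA (2.2 equiv, THF, −78 → 0 °C) forms the N,C-dianion, whose methyl-derived carbanion closes C4–C5 by the known γ-alkylation of β-enaminone dianions (6-exo-tet; only this carbanion can reach the iodide in a six-membered ring). The fallback comes back to the route at 8.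

2. Step 8. The process at risk is thermal ionisation or syn-elimination of the tertiary allylic ester, or an intramolecular ene reaction, outrunning a slow cycloaddition onto an unactivated cyclopentene face that also carries the C7 substituent. The fallback sets out from 13 and 15 and replaces the ester tether by a thermally robust temporary silicon tether. Reduction of 15 (LiAlH4, Et2O, 0 °C) gives (2E)-3-(cyclohex-1-en-1-yl)prop-2-en-1-ol F3. Alcohol 13 is silylated with diisopropylsilyl bis(trifluoromethanesulfonate) and 2,6-lutidine and then joined to F3 to give the mixed diisopropylsilyl ketal F4. The silicon-tethered intramolecular Diels–Alder reaction (xylene, 200 °C) should give the seven-membered silacycle adduct F5 with the same facial and exo control. TBAF removes silicon to give the diol F6 (C12 as CH2OH, tertiary OH on C11), and oxidative lactonisation with TEMPO and PhI(OAc)2 comes back to the route at 19.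

3. Step 3. The process at risk is over-reduction of the ring ketone on the platinum catalyst, and retro-Mannich opening of the free β-amino ketone that would scramble C6 and C7 before acylation. The fallback sets out from 8 and accepts the over-reduction. Exhaustive hydrogenation (H2, PtO2, AcOH) should give, with the same syn addition, the amino alcohol (1R,2R)-2-[(2S,6S)-6-methylpiperidin-2-yl]cyclopentan-1-ol F7, which cannot undergo a retro-Mannich reaction. N-Selective acetylation (Ac2O, MeOH, 0 °C) gives 1-[(2S,6S)-2-[(1R,2R)-2-hydroxycyclopentyl]-6-methylpiperidin-1-yl]ethan-1-one F8, and Dess–Martin oxidation comes back to the route at 10; the carbinol configuration is of no consequence.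

Further compounds
F1 | step 2 | (2Z)-2-[1-[[(2S)-4-hydroxybutan-2-yl]amino]ethylidene]cyclopentan-1-one | C[C@@H](CCO)N/C(C)=C1/CCCC1=O
F2 | step 2 | (2Z)-2-[1-[[(2S)-4-iodobutan-2-yl]amino]ethylidene]cyclopentan-1-one | C[C@@H](CCI)N/C(C)=C1/CCCC1=O
F3 | step 8 | (2E)-3-(cyclohex-1-en-1-yl)prop-2-en-1-ol | OC/C=C/C1=CCCCC1
F4 | step 8 | mixed diisopropylsilyl ketal of 13 and F3 | CC(=O)N1[C@@H](C)CCC[C@H]1[C@H]1CC=C[C@@]1(C)O[Si](C(C)C)(C(C)C)OC/C=C/C1=CCCCC1
F5 | step 8 | silicon-tethered Diels–Alder adduct (seven-membered dioxasilepane across C11–O and C12; C14=C15 alkene) | CC(=O)N1[C@@H](C)CCC[C@H]1[C@H]([C@]3(C)O[Si](C(C)C)(C(C)C)OC5)C[C@@H]2[C@H]3[C@@H]5C=C4CCCC[C@@H]24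
F6 | step 8 | diol from F5 (C12 as CH2OH on C13, tertiary OH on C11) | CC(=O)N1[C@@H](C)CCC[C@H]1[C@H]([C@]3(C)O)C[C@@H]2[C@H]3[C@H](C=C4CCCC[C@@H]24)CO
F7 | step 3 | (1R,2R)-2-[(2S,6S)-6-methylpiperidin-2-yl]cyclopentan-1-ol | N1[C@@H](C)CCC[C@H]1[C@H]1CCC[C@H]1O
F8 | step 3 | 1-[(2S,6S)-2-[(1R,2R)-2-hydroxycyclopentyl]-6-methylpiperidin-1-yl]ethan-1-one | CC(=O)N1[C@@H](C)CCC[C@H]1[C@H]1CCC[C@H]1O
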